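Whatever the temperature, both products are counted from one charge, so the excess of left-handed product over right-handed product hangs on one number: their ratio. The excess is one minus that ratio over one plus it.

| setting | green | ochre | spring | autumn | dawn | noon |
|---|---|---|---|---|---|---|
| left-handed substrate | 1 mM | 4 mM | 2.0 mM | 2.0 mM | 2.0 mM | 2.0 mM |
| right-handed substrate | 1 mM | 4 mM | 2.0 mM | 2.0 mM | 2.0 mM | 2.0 mM |
| partner | 4 mM | 4 mM | 4.00 mM | 4.00 mM | 4.00 mM | 4.00 mM |
| temperature | 35 °C | 60 °C | 60 °C |  | 40 °C | 80 °C |
| remark | run made earlier | run made earlier |  | at 40 °C until 6.0 min, from then on at 80 °C |  |  |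
| time |  |  | 12 min | 12 min | 12 min | 12 min |

| run | time / min | left-handed product / % | right-handed product / % |
|---|---|---|---|
| green | 3.00 | 27.1 | 0 |
| green | 5.00 | 35.9 | 0 |
| green | 6.00 | 40.0 | 1.6 |
| green | 8.00 | 43.2 | 0.3 |
| green | 15.0 | 47.8 | 0.1 |
| green | 20.0 | 48.5 | 0 |
| green | 30.0 | 49.5 | 0.1 |
| ochre | 0.500 | 14.5 | 0 |
| ochre | 1.33 | 25.2 | 0.2 |
| ochre | 2.50 | 31.1 | 0.2 |
| ochre | 4.00 | 37.5 | 0 |
| ochre | 6.00 | 40.2 | 0 |
| ochre | 8.00 | 40.1 | 1.1 |
| ochre | 10.0 | 42.8 | 1.3 |

(each reading ± 1 percentage point)

- partner is single-handed; left-handed substrate and right-handed substrate are mirror images of each other, charged as a racemate, each of them at the stated concentration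
- an excess is below zero if the other one leads
- the handed part of partner does not stay in what it makes, so the products of the two hands are mirror images too

1. the flask that comes out highest in excess of left-handed product over right-handed product, or "all alike" when all lie within 1.5 percentage points (spring / autumn / dawn / noon / all alike)
2. excess of left-handed product over right-handed product at the end, spring
3. excess of left-handed product over right-handed product at the end, autumn
4. excess of left-handed product over right-handed product at the end, dawn
5. excess of left-handed product over right-handed product at the end, noon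

How large is the ratio? The ochre run shows right-handed product in its last two readings, and these give 2.90% at 60 °C. The green readings of right-handed product lie mostly within the scatter of zero, so I sum the whole run and get 0.719% at 35 °C, a rough reading.

How does it move with temperature? Taking a fixed factor per degree between these two readings gives 0.950% at 40 °C. At the temperature of noon, the wrong-hand ratio, right-handed product over left-handed product, comes to 8.82%. The two hands are told apart by rate, a kinetic resolution. My excesses are 94.4% for spring, 98.1% for dawn and 83.8% for noon, so dawn leads.

What of autumn? The green run had 80.8% of its last left-handed product by 6.00 min. Weighting by that share, a first answer is 95.4%. Going round again, the readings of right-handed product, with their scatter of 1 percentage point, don't show when it forms, so I try a plain assumption instead: it counts by time at each temperature. Weighting the ratio by time gives 4.89% and an excess of 90.7%, lower than the first answer.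

The forecast names dawn, with 95% for spring, 91% for autumn, 98% for dawn and 85% for noon, which at noon is higher than mine. Its ground: “Selectivity is weakest when hot, so dawn comes out highest.”

The flasks give dawn highest: 91.2% for spring, 89.7% for autumn, 97.2% for dawn and 87.5% for noon.

    right-handed substrate ⇌ achiral form (K = 1.20, k = 0.00519 /s, Ea = 91.0 kJ/mol, ΔH = 5.00 kJ/mol)
    achiral form → waste (k = 0.00106 /s, Ea = 106 kJ/mol)
    2 partner → homo dimer (k = 0.423 /M/s, Ea = 54.0 kJ/mol)
    left-handed substrate ⇌ achiral form (K = 1.20, k = 0.00519 /s, Ea = 91.0 kJ/mol, ΔH = 5.00 kJ/mol)
    partner + left-handed substrate → left-handed product (k = 8.34 /M/s, Ea = 38.0 kJ/mol)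
    partner + right-handed substrate → right-handed product (k = 0.200 /M/s, Ea = 74.0 kJ/mol)
    (constants at 80 °C)

Noon ends at a ratio of 6.68%, lower than the 8.82% reckoned. A neighbour of noon has 6.8 mM of partner, with the other charges and the time held. Scaling by [partner], the reckoned ratio becomes 15.0%, and noon's own ratio becomes 11.4%, an excess of 79.5%. That neighbour ends at a ratio of 10.1% and an excess of 81.6%.

The readings stem from a simulated flask with constants of no real substance, noise included.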